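No rate constant is given, and for a bracket you need none: count turnovers.

| flask | substrate | partner | remark | time |
|---|---|---|---|---|
| Friday's | 0.050 M | 0.14 M | run made earlier |  |
| Saturday's | 0.050 M | 0.22 M | run made earlier |  |
| Sunday's | 0.10 M | 0.10 M | run made earlier |  |
| flask | 0.050 M | 0.100 M |  | 50 min |

| run | time / min | single product / % | substrate / % |
|---|---|---|---|
| Friday's | 4.00 | 60.8 | 0 |
| Friday's | 12.0 | 61.1 | 0 |
| Friday's | 20.0 | 61.8 | 0 |
| Friday's | 30.0 | 60.0 | 0 |
| Friday's | 50.0 | 62.4 | 2.5 |
| Friday's | 60.0 | 60.8 | 0 |
| Saturday's | 5.00 | 30.6 | 1.2 |
| Saturday's | 8.00 | 31.4 | 0.9 |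
| Saturday's | 12.0 | 30.1 | 0 |
| Saturday's | 20.0 | 31.2 | 3.2 |
| Saturday's | 40.0 | 32.3 | 0.4 |
| Saturday's | 60.0 | 29.0 | 0 |
| Sunday's | 5.00 | 75.1 | 23.1 |
| Sunday's | 15.0 | 71.8 | 23.5 |
| Sunday's | 30.0 | 71.7 | 23.4 |
| Sunday's | 40.0 | 71.6 | 24.3 |
| Sunday's | 60.0 | 70.4 | 24.3 |

(readings scatter by 1 percentage point)

- the analysis behind the earlier runs scatters by 1 percentage point, standard deviation
- a reading or a percentage of single product counts all its forms, free or not

1. equivalents of partner to substrate, everything else as given, that leave most single product at 50 min
2. the amount of single product then, in percent of the substrate charged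
3. the amount of single product with the amounts as given

Friday's and Saturday's readings lie flat within the scatter, and Sunday's do from the second reading on, so read each run as one end state. Take what is neither substrate nor single product as double product, which took partner twice. Turnovers, the partner taken up per substrate charged, are then two minus the single-product fraction minus twice the substrate fraction, the substrate being negligible on Friday and Saturday. That gives 1.39 on Friday, 1.69 on Saturday and, from a mean single product of 72.1%, 0.804 on Sunday.

Divided by the equivalents charged, this is partner's useful share: 49.6% on Friday and 38.5% on Saturday, both at this flask's substrate charge. Run that trend on to this flask's 2.00 equivalents and you get a useful share of 55.2%, hence 1.10 turnovers.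

At those turnovers leftover substrate lowers single product, so if the trend holds, your upper bound for the flask is 89.7%. Single product against turnovers rises and falls, and if the runs share one such arched curve, it lies above its chord. On that assumption the line from Sunday's point to Friday's gives 66.5% as your lower bound.

The forecast, holding that “the reaction has stopped rather than run out”, says 75%, inside your bracket, and a best of 77% at 1.66 equiv.

The flask gives 75.8%, also inside, and its best is 77.5% at 1.72 equiv.

    substrate + partner → single product (k = 11.0 L mol⁻¹ s⁻¹)
    partner + single product → double product (k = 3.00 L mol⁻¹ s⁻¹)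
    crystals ⇌ single product, rate k3*(cs3 - [single product]) while solid is left; crystals form when [single product] > cs3 (solubility = 9.20 mM, k = 2.50 s⁻¹)
    partner → decomposed reagent (k = 0.120 s⁻¹)

Partner's half-life by the loss to decomposed reagent alone, 0.096 min, is far shorter than the 50 min allowed. In the flask at 0.0125 min the making of single product uses partner 2.3 times as fast as that loss does, and by 5.00 min partner, the limiting reagent here, stands at 0% of its charge. The share reckoned as 55.2% comes out at 59.6% in this flask. In the neighbour flask at 3.40 equiv the trend gives 45.4%, and the useful share of that flask comes out at 44.1%.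

The readings come from a simulation from invented constants.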